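## The problem

Compound 17 is an open-chain bis(bibenzyl) with four benzene rings. Ring A (3-hydroxyphenyl) and ring B (para-phenylene) are joined by one ethylene bridge, ring C and ring D (2,5-dihydroxyphenyl) by a second, and rings B and C by a diaryl ether oxygen. There is no stereocenter, so the difficulty lies entirely in regiochemistry and in the timing of functional groups. Ring C is the crux: it carries a free hydroxyl at C1, the aryloxy group at C2 and the ethylene chain at C4. It is therefore a catechol in which only the oxygen meta to the chain is arylated, and any route through a preformed catechol has to tell two nearly equivalent oxygens apart. Ring D is a hydroquinone, easily oxidised to the quinone, so its oxygens and that of ring A must stay masked until the last step, and the unmasking must leave the diaryl ether intact. The two ArCH2CH2Ar bridges are unactivated and are best bought as a chain or made by saturating a carbon–carbon multiple bond. The enabling feature is that C1(OH)–C2(OAr)–C3(H)–C4(chain) of ring C maps onto C1(=O)–C2=C3–C4(R) of a 4-substituted cyclohex-2-enone. C2 of that enone can be made electrophilic as an epoxide and take the ring B phenoxide, while C1 carries the only oxygen ring C ever has before that, so the catechol problem does not arise. Such an enone is the annulation product of an α-unbranched aldehyde with methyl vinyl ketone, C4 and its chain being the aldehyde α-carbon and its substituent.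

## Retrosynthesis

From 17 to 16, only the three O–CH3 bonds on rings A and D are cut. Methyl ethers are preferred because 1 is bought already methylated and they survive every planned step (hydride, oxidant, enamine, alkaline peroxide, phenoxide, palladium under oxygen). The ring C hydroxyl needs no protection because it appears only one step earlier. The forward reaction must cleave O–CH3 bonds with a Lewis acid and spare the Ar–O–Ar linkage.

From 16 to 14, no skeletal bond is cut. Ring C is taken back by two hydrogen atoms to the 2-aryloxycyclohex-2-enone 14, the dienone 15 being the keto tautomer that lies between them. This turns C1 into a carbonyl and exposes C2 as its α-carbon. The forward dehydrogenation has to tolerate three electron-rich arenes and two benzylic bridges. A catalytic aerobic palladium method is therefore chosen over iodine- or quinone-based oxidants, which could halogenate or oxidise rings A and D.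

From 14 to 8 and 12, the C2–O ether bond is cut. The neighbouring cut, between the oxygen and ring B, would need a metal-mediated coupling of a ring C catechol derivative and with it the oxygen differentiation this plan avoids. At the enone oxidation level the bond forms when the phenoxide of 12 opens epoxy ketone 8 next to the carbonyl and the hydroxy ketone 13 loses water. The cut is convergent and gives halves of similar size (C16 and C15). The forward reaction must attack C2 and not C3; C2 is activated by the carbonyl and C3 is flanked by the substituted C4.

From 8 to 7, the two C–O bonds of the oxirane are removed. Nucleophilic epoxidation is specific to the electron-poor enone double bond and needs no metal. An α-halo enone as the C2 electrophile would bring back a metal-catalysed C–O coupling.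

From 7 to 3 and 4 (the key disconnection), the C4–C5 bond and the C2–C3 bond are cut. Attaching the two-carbon arm to a preformed six-membered enone by enolate alkylation would suffer from β-elimination of the 2-arylethyl electrophile. Partial reduction of a para-alkylated anisole would reduce ring D as well. The annulation instead builds ring C from acyclic pieces: C3 and C4 come from aldehyde 3, and C1, C2, C5 and C6 from enone 4. One ring and two carbon–carbon bonds are removed, leaving a linear aldehyde and a commodity chemical. The forward reaction must achieve a single conjugate addition at the aldehyde α-carbon, through enamine 5, and then aldol closure of keto aldehyde 6.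

From 3 through 2 to 1, only the oxidation level of the terminal carbon changes. Acid 1 is purchasable and already contains ring D and all four chain carbons.

From 12 through 11 to 9 and 10, the bridge is first taken back to an alkyne and the bond between the alkyne carbon and ring B is then cut. A Wittig union of two benzylic carbons would need a protecting group on the phenol, a separate phosphonium salt preparation, and would give a mixture of alkene isomers. The alkyne route takes two steps, tolerates the free phenol, and gives single compounds.

## Roads not taken

Alternative 1: The cut runs through ring B, which is assembled by cycloaddition of the aryl ethynyl ether A1 (carrying rings C and D) onto methyl coumalate A2. The bridged lactone then expels its carboxylate bridge to give the methyl 4-aryloxybenzoate A3.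
- Merits: the ether oxygen is in place before ring B exists, the polarisation of both partners puts the aryloxy group para to the ester, and no metal is needed. The regiochemical outcome at ring B is as secure as anything in the chosen plan.
- Weak points for this target:
  - Ring B is an unadorned para-phenylene that can be bought (as in 9), so a ring and two C–C bonds are spent where none is needed.
  - A1 presupposes a ring C phenol whose two catechol oxygens are already distinguished, which moves the central problem into a starting material.
  - A1 takes about two further steps from that phenol, and aryl ynol ethers are sensitive to moisture and heat while the cycloaddition needs prolonged heating.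
  - The ester of A3 must still be converted into the ethylene bridge and ring A (reduction, olefination, hydrogenation) before demethylation.
- Comparison: both plans avoid a metal-mediated ether coupling. Alternative 1 is longer and builds the one ring that needs no construction, whereas the chosen plan builds the ring that carries the regiochemical problem.

Alternative 2: Ring D is cut into three pieces. The alkenyl(methoxy)carbene chromium complex A4, the terminal alkyne A5 (already holding rings A, B and C) and one carbonyl ligand combine in a Dötz benzannulation to give the 4-methoxyphenol A6.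
- Merits: three C–C bonds and a ring form in one step, a terminal alkyne gives reliable regiochemistry, and the two hydroquinone oxygens emerge differentiated.
- Weak points for this target:
  - The differentiation is of no use, since both oxygens end as free hydroxyls, and ring D is the simplest part of the molecule (it is bought ready-made in 1).
  - A5 already contains the diaryl ether and the 1,2,4-pattern of ring C, so the real problems must be solved beforehand by other means.
  - The key step uses stoichiometric chromium late in the route, the unsubstituted vinyl carbene complex A4 is fragile, and A6 is an oxidation-prone phenol that still needs demethylation.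
- Comparison: the benzannulation is more convergent at the end than the chosen plan, but it spends its ring-forming step where the molecule is simplest. The chosen plan forms the same number of rings with cheap reagents at the point of greatest difficulty.

Alternative 3: Both aryl–CH2 bonds are cut. This leaves the dihalogenated core 4-bromo-2-(4-iodophenoxy)-1-methoxybenzene A7 and two B-(2-arylethyl)-9-borabicyclononanes, A8 for ring A and A9 for ring D, each from hydroboration of the corresponding vinylarene. One palladium catalyst couples the iodide of A7 with A8 at room temperature and then the bromide with A9 on heating. The product is the tetramethyl ether A10, and one demethylation gives 17.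
- Merits: this is the shortest road, about five operations against nine, and every bond formation is of an established type. On step count and convergence it is better than the chosen plan.
- Weak points for this target:
  - Iodide must be discriminated completely from bromide in one flask, or isomers of A10 with the two arms exchanged will form and be hard to separate.
  - The second coupling is on an electron-rich bromide para to a methoxy group.
  - A7 must be made by a copper-mediated etherification of a ring C phenol whose substitution pattern and oxygen differentiation are bought, not made.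
  - The ring C oxygen carries a fourth methyl group, to be removed next to the diaryl ether.
- Comparison: against the shorter count the chosen plan sets four things. The ring C regiochemistry follows from mechanism, there is no halogen selectivity to control and no stoichiometric borane, the ring C hydroxyl appears unprotected, and ring C analogues are reached by changing only the aldehyde.

Key step: step 3

Assumption: 1, 4, 9 and 10 are taken as purchasable; the ring C intermediates 6, 7, 8, 13, 14 and 15 are racemates or diastereomer mixtures whose configuration is erased on aromatisation, so their SMILES carry no stereodescriptors.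

## Route

Step 1
Reactants: 1 4-(2,5-dimethoxyphenyl)butanoic acid
Product: 2 4-(2,5-dimethoxyphenyl)butan-1-ol
Conditions: LiAlH4, THF, 0 °C to rt
Reagents that add atoms: none
Why: Hydride reduction of a carboxylic acid to the primary alcohol with LiAlH4; the aryl methyl ethers are inert to hydride.

Step 2
Reactants: 2 4-(2,5-dimethoxyphenyl)butan-1-ol
Product: 3 4-(2,5-dimethoxyphenyl)butanal
Conditions: Dess–Martin periodinane, CH2Cl2, 0 °C to rt
Reagents that add atoms: none
Why: Dess–Martin oxidation of a primary alcohol stops at the aldehyde under neutral, non-aqueous conditions, and with no electrophilic halogen present the electron-rich ring D should be untouched.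

Step 3
Reactants: 3 4-(2,5-dimethoxyphenyl)butanal; 4 methyl vinyl ketone (but-3-en-2-one)
Product: 7 racemic 4-[2-(2,5-dimethoxyphenyl)ethyl]cyclohex-2-en-1-one, via enamine 5 (not isolated), via keto aldehyde 6 (not isolated)
Conditions: pyrrolidine (1.2 equiv), 4 Å MS, PhMe, 0 °C to rt; 4 (1.2 equiv), 0 °C to rt; then AcOH–NaOAc–H2O, 90 °C
Reagents that add atoms: none
Why: Condensation of 3 with pyrrolidine should give the E-enamine 5, whose β-carbon (the former aldehyde α-carbon, the future C4) adds to the terminal carbon of 4 in a Michael addition that forms the C4–C5 bond, and hydrolysis of the resulting enamine releases keto aldehyde 6. In the hot acetate buffer the methyl ketone of 6, as its enol or pyrrolidine enamine, attacks the aldehyde carbon to form the C2–C3 bond, and the aldol adduct dehydrates to the conjugated enone 7. The closest known reaction type is the Stork enamine variant of the Robinson annulation, in which aldehyde enamines and methyl vinyl ketone give 4-substituted cyclohex-2-enones. Ring C closes in a 6-(enolendo)-exo-trig aldol; the other enolisable position of the ketone could only close a four-membered ring, so a single constitution is expected. The one new stereocenter, C4, forms racemic without control, which is acceptable because it becomes an aromatic carbon in step 8. The step needs a single C-alkylation at the aldehyde α-carbon and cross-condensation over self-condensation: the neutral enamine keeps enolate and free base out of the Michael stage, the monoadduct enamine is more substituted and too hindered to add a second enone, and slow addition of 4 at 0 °C to preformed 5 keeps free aldehyde away from its own enamine. The placing of the chain at C4 follows from the connectivity of the reaction and needs no directing group.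

Step 4
Reactants: 7 racemic 4-[2-(2,5-dimethoxyphenyl)ethyl]cyclohex-2-en-1-one
Product: 8 5-[2-(2,5-dimethoxyphenyl)ethyl]-7-oxabicyclo[4.1.0]heptan-2-one (racemic; epoxide mainly trans to the chain)
Conditions: 30% aq H2O2, NaOH (cat.), MeOH, 0 °C
Reagents that add atoms: hydrogen peroxide, OO
Why: Weitz–Scheffer nucleophilic epoxidation: hydroperoxide adds conjugately to the enone and the enolate closes the oxirane, so only the electron-poor C2=C3 bond reacts and the arenes are spared. Oxygen should enter mainly anti to the C4 chain, but either diastereomer serves because C2, C3 and C4 all become sp2 later.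

Step 5
Reactants: 9 4-iodophenol; 10 1-ethynyl-3-methoxybenzene
Product: 11 4-[(3-methoxyphenyl)ethynyl]phenol
Conditions: PdCl2(PPh3)2 (2 mol%), CuI (4 mol%), Et3N, THF, rt
Reagents that add atoms: none
Why: Sonogashira coupling of an aryl iodide with a terminal arylalkyne proceeds at room temperature and tolerates a free phenol, so no protecting group is needed.

Step 6
Reactants: 11 4-[(3-methoxyphenyl)ethynyl]phenol
Product: 12 4-[2-(3-methoxyphenyl)ethyl]phenol
Conditions: H2 (1 atm), 10% Pd/C, EtOAc–EtOH, rt
Reagents that add atoms: none
Why: Heterogeneous catalytic hydrogenation saturates the diarylalkyne to the bibenzyl; the aryl ether and phenol are not reduced under these conditions.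

Step 7
Reactants: 8 5-[2-(2,5-dimethoxyphenyl)ethyl]-7-oxabicyclo[4.1.0]heptan-2-one; 12 4-[2-(3-methoxyphenyl)ethyl]phenol
Product: 14 racemic 4-[2-(2,5-dimethoxyphenyl)ethyl]-2-{4-[2-(3-methoxyphenyl)ethyl]phenoxy}cyclohex-2-en-1-one, via hydroxy ketone 13 (not isolated)
Conditions: 12 (1.2 equiv), KH (0.2 equiv), 18-crown-6 (0.2 equiv), THF, rt to 60 °C
Reagents that add atoms: none
Why: Phenoxide opening of an α,β-epoxy ketone at the carbon next to the carbonyl (SN2 accelerated by the adjacent C=O, while C3 is flanked by the branched C4), followed by E1cB loss of water from β-hydroxy ketone 13, is the known route from epoxy ketones to 2-aryloxy enones. The hydroxide released regenerates phenoxide from the excess of 12, so the base is needed only in catalytic amount.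

Step 8
Reactants: 14 racemic 4-[2-(2,5-dimethoxyphenyl)ethyl]-2-{4-[2-(3-methoxyphenyl)ethyl]phenoxy}cyclohex-2-en-1-one
Product: 16 4-[2-(2,5-dimethoxyphenyl)ethyl]-2-{4-[2-(3-methoxyphenyl)ethyl]phenoxy}phenol, via dienone 15 (not isolated)
Conditions: Pd(OCOCF3)2 (5 mol%), 2-(dimethylamino)pyridine (10 mol%), TsOH·H2O (20 mol%), O2 (1 atm), DMSO, 80 °C
Reagents that add atoms: none
Why: Palladium-catalysed aerobic dehydrogenation of a cyclohexenone to a phenol: the palladium enolate at C6 undergoes β-hydride elimination to dienone 15, which tautomerises irreversibly to the phenol while O2 reoxidises the catalyst. No electrophilic halogen is present, so rings A and D should not be halogenated.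

Step 9
Reactants: 16 4-[2-(2,5-dimethoxyphenyl)ethyl]-2-{4-[2-(3-methoxyphenyl)ethyl]phenoxy}phenol
Product: 17 2-[2-(4-hydroxy-3-{4-[2-(3-hydroxyphenyl)ethyl]phenoxy}phenyl)ethyl]benzene-1,4-diol
Conditions: BBr3 (6 equiv), CH2Cl2, −78 °C to rt; H2O quench under Ar
Reagents that add atoms: none
Why: Lewis-acid cleavage of aryl methyl ethers with BBr3 (bromide attacks the methyl of the boron–ether adduct); the diaryl ether has no sp3 carbon on oxygen and should survive. Work-up under argon keeps the hydroquinone of ring D from oxidising.

## Compound list

1 | 4-(2,5-dimethoxyphenyl)butanoic acid | OC(=O)CCCc1cc(OC)ccc1OC | starting material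
2 | 4-(2,5-dimethoxyphenyl)butan-1-ol | OCCCCc1cc(OC)ccc1OC | intermediate
3 | 4-(2,5-dimethoxyphenyl)butanal | O=CCCCc1cc(OC)ccc1OC | intermediate
4 | methyl vinyl ketone (but-3-en-2-one) | CC(=O)C=C | starting material
5 | 1-[(1E)-4-(2,5-dimethoxyphenyl)but-1-en-1-yl]pyrrolidine | COc1ccc(OC)c(CC/C=C/N2CCCC2)c1 | intermediate
6 | racemic 2-[2-(2,5-dimethoxyphenyl)ethyl]-5-oxohexanal | CC(=O)CCC(C=O)CCc1cc(OC)ccc1OC | intermediate
7 | racemic 4-[2-(2,5-dimethoxyphenyl)ethyl]cyclohex-2-en-1-one | O=C1C=CC(CCc2cc(OC)ccc2OC)CC1 | intermediate
8 | 5-[2-(2,5-dimethoxyphenyl)ethyl]-7-oxabicyclo[4.1.0]heptan-2-one (racemic, diastereomer mixture) | O=C1CCC(CCc2cc(OC)ccc2OC)C2OC12 | intermediate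
9 | 4-iodophenol | Oc1ccc(I)cc1 | starting material
10 | 1-ethynyl-3-methoxybenzene | COc1cccc(C#C)c1 | starting material
11 | 4-[(3-methoxyphenyl)ethynyl]phenol | COc1cccc(C#Cc2ccc(O)cc2)c1 | intermediate
12 | 4-[2-(3-methoxyphenyl)ethyl]phenol | COc1cccc(CCc2ccc(O)cc2)c1 | intermediate
13 | 4-[2-(2,5-dimethoxyphenyl)ethyl]-3-hydroxy-2-{4-[2-(3-methoxyphenyl)ethyl]phenoxy}cyclohexan-1-one (racemic, diastereomer mixture) | COc1cccc(CCc2ccc(OC3C(O)C(CCc4cc(OC)ccc4OC)CCC3=O)cc2)c1 | intermediate
14 | racemic 4-[2-(2,5-dimethoxyphenyl)ethyl]-2-{4-[2-(3-methoxyphenyl)ethyl]phenoxy}cyclohex-2-en-1-one | COc1cccc(CCc2ccc(OC3=CC(CCc4cc(OC)ccc4OC)CCC3=O)cc2)c1 | intermediate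
15 | racemic 4-[2-(2,5-dimethoxyphenyl)ethyl]-2-{4-[2-(3-methoxyphenyl)ethyl]phenoxy}cyclohexa-2,5-dien-1-one | COc1cccc(CCc2ccc(OC3=CC(CCc4cc(OC)ccc4OC)C=CC3=O)cc2)c1 | intermediate
16 | 4-[2-(2,5-dimethoxyphenyl)ethyl]-2-{4-[2-(3-methoxyphenyl)ethyl]phenoxy}phenol | COc1cccc(CCc2ccc(Oc3cc(CCc4cc(OC)ccc4OC)ccc3O)cc2)c1 | intermediate
17 | 2-[2-(4-hydroxy-3-{4-[2-(3-hydroxyphenyl)ethyl]phenoxy}phenyl)ethyl]benzene-1,4-diol | Oc1cccc(CCc2ccc(Oc3cc(CCc4cc(O)ccc4O)ccc3O)cc2)c1 | target

Total step count: 9. Longest linear sequence: 7 steps (steps 1, 2, 3, 4, 7, 8, 9); steps 5 and 6 are the side branch that supplies 12.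

## Least certain steps

Step 3 (key step). The most likely failure is self-condensation of the unbranched aldehyde through its own enamine, with polymerisation of 4 or a second conjugate addition as further losses. All of these would lower the amount of 6 reaching the aldol stage. The fallback forms the C4–C5 bond by alkylation instead of conjugate addition. It sets out from 3, which is condensed with cyclohexylamine to N-cyclohexyl-4-(2,5-dimethoxyphenyl)butan-1-imine F1. Deprotonation with LiN(iPr)2 in THF at −78 °C and alkylation of the aza-enolate with 2-(2-bromoethyl)-2-methyl-1,3-dioxolane (a masked form of 4) should give the alkylated imine N-cyclohexyl-2-[2-(2,5-dimethoxyphenyl)ethyl]-4-(2-methyl-1,3-dioxolan-2-yl)butan-1-imine F2. Warm aqueous HCl then hydrolyses imine and dioxolane to keto aldehyde 6, which closes and dehydrates in the same acid to rejoin the route at 7.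

Step 7. Three things may go wrong. Hydroxide released in the dehydration may compete with phenoxide for the epoxide. The base may isomerise or ring-open the epoxy ketone through retro-aldol of 13. The sequence may also stall at the hydroxy ketone stage. The fallback forms the C2–O bond by SN2 at an α-halo ketone and uses the symmetry of a 4-substituted cyclohexanone. It sets out from 7 and is one step longer.
- Hydrogenation of 7 over Pd/C gives 4-[2-(2,5-dimethoxyphenyl)ethyl]cyclohexan-1-one F3, whose two α-positions are equivalent.
- PhNMe3Br3 in THF at 0 °C, a reagent selective for enol over arene bromination, gives 2-bromo-4-[2-(2,5-dimethoxyphenyl)ethyl]cyclohexan-1-one F4.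
- Displacement with 12 and K2CO3 in acetone gives 4-[2-(2,5-dimethoxyphenyl)ethyl]-2-{4-[2-(3-methoxyphenyl)ethyl]phenoxy}cyclohexan-1-one F5.
- Under the conditions of step 8, F5 should be dehydrogenated twice in one flask. The first dehydrogenation gives enone 14 or its isomer 4-[2-(2,5-dimethoxyphenyl)ethyl]-6-{4-[2-(3-methoxyphenyl)ethyl]phenoxy}cyclohex-2-en-1-one F6. Both converge on dienone 15, and the route is rejoined at 16.

Step 8. The dehydrogenation may stall if palladium enolate formation beside the oxygen-substituted enone is slow, the catalyst may deposit as palladium metal, or the electron-rich product phenol may be oxidised further under oxygen. The fallback replaces catalytic dehydrogenation by selenoxide elimination. It sets out from 14, which is deprotonated kinetically at C6 with LiN(iPr)2 in THF at −78 °C and treated with PhSeCl to give 4-[2-(2,5-dimethoxyphenyl)ethyl]-2-{4-[2-(3-methoxyphenyl)ethyl]phenoxy}-6-(phenylselanyl)cyclohex-2-en-1-one F7. Oxidation with H2O2 in CH2Cl2 at 0 °C gives the selenoxide 4-[2-(2,5-dimethoxyphenyl)ethyl]-2-{4-[2-(3-methoxyphenyl)ethyl]phenoxy}-6-(phenylseleninyl)cyclohex-2-en-1-one F8. Syn-elimination gives dienone 15, which tautomerises to rejoin the route at 16.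

## Further compounds

F1 | step 3 | N-cyclohexyl-4-(2,5-dimethoxyphenyl)butan-1-imine | COc1ccc(OC)c(CCC/C=N/C2CCCCC2)c1
F2 | step 3 | racemic N-cyclohexyl-2-[2-(2,5-dimethoxyphenyl)ethyl]-4-(2-methyl-1,3-dioxolan-2-yl)butan-1-imine | COc1ccc(OC)c(CCC(CCC2(C)OCCO2)/C=N/C2CCCCC2)c1
F3 | step 7 | 4-[2-(2,5-dimethoxyphenyl)ethyl]cyclohexan-1-one | O=C1CCC(CCc2cc(OC)ccc2OC)CC1
F4 | step 7 | 2-bromo-4-[2-(2,5-dimethoxyphenyl)ethyl]cyclohexan-1-one (racemic, diastereomer mixture) | O=C1CCC(CCc2cc(OC)ccc2OC)CC1Br
F5 | step 7 | 4-[2-(2,5-dimethoxyphenyl)ethyl]-2-{4-[2-(3-methoxyphenyl)ethyl]phenoxy}cyclohexan-1-one (racemic, diastereomer mixture) | COc1cccc(CCc2ccc(OC3CC(CCc4cc(OC)ccc4OC)CCC3=O)cc2)c1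
F6 | step 7 | 4-[2-(2,5-dimethoxyphenyl)ethyl]-6-{4-[2-(3-methoxyphenyl)ethyl]phenoxy}cyclohex-2-en-1-one (racemic, diastereomer mixture) | COc1cccc(CCc2ccc(OC3CC(CCc4cc(OC)ccc4OC)C=CC3=O)cc2)c1
F7 | step 8 | 4-[2-(2,5-dimethoxyphenyl)ethyl]-2-{4-[2-(3-methoxyphenyl)ethyl]phenoxy}-6-(phenylselanyl)cyclohex-2-en-1-one (racemic, diastereomer mixture) | COc1cccc(CCc2ccc(OC3=CC(CCc4cc(OC)ccc4OC)CC([Se]c4ccccc4)C3=O)cc2)c1
F8 | step 8 | 4-[2-(2,5-dimethoxyphenyl)ethyl]-2-{4-[2-(3-methoxyphenyl)ethyl]phenoxy}-6-(phenylseleninyl)cyclohex-2-en-1-one (racemic, diastereomer mixture) | COc1cccc(CCc2ccc(OC3=CC(CCc4cc(OC)ccc4OC)CC([Se](=O)c4ccccc4)C3=O)cc2)c1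
A1 | alternative 1 | 2-{2-[3-(ethynyloxy)-4-methoxyphenyl]ethyl}-1,4-dimethoxybenzene | C#COc1cc(CCc2cc(OC)ccc2OC)ccc1OC
A2 | alternative 1 | methyl coumalate (methyl 2-oxo-2H-pyran-5-carboxylate) | COC(=O)C1=COC(=O)C=C1
A3 | alternative 1 | methyl 4-{5-[2-(2,5-dimethoxyphenyl)ethyl]-2-methoxyphenoxy}benzoate | COC(=O)c1ccc(Oc2cc(CCc3cc(OC)ccc3OC)ccc2OC)cc1
A4 | alternative 2 | pentacarbonyl(1-methoxyprop-2-en-1-ylidene)chromium | COC(C=C)=[Cr](=C=O)(=C=O)(=C=O)(=C=O)=C=O
A5 | alternative 2 | 4-(but-3-yn-1-yl)-1-methoxy-2-{4-[2-(3-methoxyphenyl)ethyl]phenoxy}benzene | C#CCCc1ccc(OC)c(Oc2ccc(CCc3cccc(OC)c3)cc2)c1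
A6 | alternative 2 | 4-methoxy-2-[2-(4-methoxy-3-{4-[2-(3-methoxyphenyl)ethyl]phenoxy}phenyl)ethyl]phenol | COc1ccc(O)c(CCc2ccc(OC)c(Oc3ccc(CCc4cccc(OC)c4)cc3)c2)c1
A7 | alternative 3 | 4-bromo-2-(4-iodophenoxy)-1-methoxybenzene | COc1ccc(Br)cc1Oc1ccc(I)cc1
A8 | alternative 3 | 9-[2-(3-methoxyphenyl)ethyl]-9-borabicyclo[3.3.1]nonane | COc1cccc(CCB2C3CCCC2CCC3)c1
A9 | alternative 3 | 9-[2-(2,5-dimethoxyphenyl)ethyl]-9-borabicyclo[3.3.1]nonane | COc1ccc(OC)c(CCB2C3CCCC2CCC3)c1
A10 | alternative 3 | 2-[2-(4-methoxy-3-{4-[2-(3-methoxyphenyl)ethyl]phenoxy}phenyl)ethyl]-1,4-dimethoxybenzene | COc1cccc(CCc2ccc(Oc3cc(CCc4cc(OC)ccc4OC)ccc3OC)cc2)c1
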